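## Retrosynthetic overview
1. The rings are lettered A–G, from the 2,4,6-trihydroxyphenoxy end to the 3,4,5-trihydroxyphenoxy end. The target comes from its heptadeca-O-methyl ether by one global O-demethylation. No ring is built, because all seven benzene rings are bought.
2. All six disconnections are diaryl ether C–O bonds, each cut as a hindered phenol O–H plus a less hindered aryl C–halogen. The last cut is E–O–F (A–E phenol + F–G bromide), and before it C–O–D (A–C phenol + D–E bromide).
3. Rings C and E enter as ortho-bromobenzaldehydes. The CHO group steers copper to its own C–Br bond (a new transient-imine-directed Ullmann coupling), so unprotected 4-bromo-2,6-dimethoxyphenol serves as rings B, D and F. The CHO group is then converted into the next phenol by Baeyer–Villiger oxidation.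
4. Order of joining: B–C, A–B, CHO→OH, D–E, C–D, CHO→OH, F–G, E–F, demethylation.

Assumption: the SMILES holds no stereocentre and the diaryl ether axes rotate freely, so the target is achiral and there is no configuration to set.

## Route

Step 1
Reactants: 1 5-bromo-1,2,3-trimethoxybenzene
Product: 3 6-bromo-2,3,4-trimethoxybenzaldehyde, via chloro ether 2 (not isolated)
Conditions: Cl2CHOMe (1.5 equiv), TiCl4 (2.0 equiv), CH2Cl2, −10 → 0 °C; then ice-water
Reagents that add atoms: dichloromethyl methyl ether, COC(Cl)Cl; water, O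
Why: Rieche formylation (Friedel–Crafts type) works because three OMe groups keep the ring nucleophilic despite Br, the two free positions of 1 are equivalent so only one regioisomer can form, and the racemic chloro ether 2 collapses to the achiral aldehyde on hydrolysis.

Step 2
Reactants: 3 6-bromo-2,3,4-trimethoxybenzaldehyde; 4 4-bromo-2,6-dimethoxyphenol
Product: 7 6-(4-bromo-2,6-dimethoxyphenoxy)-2,3,4-trimethoxybenzaldehyde, via bromoaryl aldimine 5 (not isolated), via aryloxy aldimine 6 (not isolated)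
Conditions: CuI (10 mol %), 2-aminoisobutyric acid (25 mol %), K3PO4 (2 equiv), DMSO, 50 °C, Ar
Reagents that add atoms: none
Why: Proposed new method: a transient-directing-group Ullmann etherification in which catalytic 2-aminoisobutyric acid (no α-H, so no azaallyl or aldol chemistry, and hindered against N-arylation) condenses reversibly with the aldehyde to an (E)-imino-carboxylate that binds Cu(I) as an anionic N,O-chelate next to the ortho C–Br bond, so oxidative addition is intramolecular (five-membered cupracycle) and runs at 50 °C, where the undirected, phenoxide-deactivated para C–Br of 4 and the para C–Br of 7 are inert, after which bromide/phenoxide exchange, C–O reductive elimination from Cu(III) and imine hydrolysis release 7 and the amino acid; the closest known reaction types are the ortho-carboxylate-accelerated (Hurtley-type) Ullmann coupling, the amino-acid-ligated Ullmann ether synthesis and transient imine directing groups in Pd- and Cu-mediated C–H functionalisation of benzaldehydes.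

Step 3
Reactants: 7 6-(4-bromo-2,6-dimethoxyphenoxy)-2,3,4-trimethoxybenzaldehyde; 8 2,4,6-trimethoxyphenol
Product: 9 6-[2,6-dimethoxy-4-(2,4,6-trimethoxyphenoxy)phenoxy]-2,3,4-trimethoxybenzaldehyde
Conditions: 8 (1.5 equiv), CuI (10 mol %), picolinic acid (20 mol %), K3PO4 (2 equiv), degassed DMSO, 90 °C, Ar
Reagents that add atoms: none
Why: This ligand-accelerated Ullmann diaryl ether synthesis is clean because 7 carries the only C–Br and 8 the only O–H in the flask, picolinate-ligated Cu(I) is the established system for di-ortho-substituted phenols with unhindered aryl bromides, and the non-enolisable aldehyde tolerates K3PO4.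

Step 4
Reactants: 9 6-[2,6-dimethoxy-4-(2,4,6-trimethoxyphenoxy)phenoxy]-2,3,4-trimethoxybenzaldehyde
Product: 11 6-[2,6-dimethoxy-4-(2,4,6-trimethoxyphenoxy)phenoxy]-2,3,4-trimethoxyphenol, via trimer formate 10 (not isolated)
Conditions: mCPBA (1.3 equiv), CH2Cl2, 0 °C → rt; then K2CO3 (cat.), MeOH, rt, Ar
Reagents that add atoms: mCPBA, O=C(OO)c1cccc(Cl)c1
Why: In this Baeyer–Villiger (Dakin-type) oxidation the very electron-rich aryl group migrates in preference to H to give the aryl formate, which catalytic methoxide cleaves at rt, while methyl and diaryl ethers are untouched.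

Step 5
Reactants: 12 2-bromo-4,6-dimethoxybenzaldehyde; 4 4-bromo-2,6-dimethoxyphenol
Product: 15 2-(4-bromo-2,6-dimethoxyphenoxy)-4,6-dimethoxybenzaldehyde, via bromoaryl aldimine 13 (not isolated), via aryloxy aldimine 14 (not isolated)
Conditions: CuI (10 mol %), 2-aminoisobutyric acid (25 mol %), K3PO4 (2 equiv), DMSO, 50 °C, Ar
Reagents that add atoms: none
Why: Proposed new method: the same transient-imine-directed Ullmann etherification as in step 2, in which the reversibly formed (E)-imino-carboxylate chelates Cu(I) and delivers it intramolecularly into the ortho C–Br bond of 12 (five-membered cupracycle, then phenoxide exchange, C–O reductive elimination and imine hydrolysis), so only this bromide reacts at 50 °C and the para bromide of 4 and 15 survives; the closest known reaction types are Hurtley-type ortho-assisted Ullmann coupling, amino-acid-ligated Ullmann ether synthesis and transient imine directing groups in C–H functionalisation.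

Step 6
Reactants: 11 6-[2,6-dimethoxy-4-(2,4,6-trimethoxyphenoxy)phenoxy]-2,3,4-trimethoxyphenol; 15 2-(4-bromo-2,6-dimethoxyphenoxy)-4,6-dimethoxybenzaldehyde
Product: 16 2-(4-{6-[2,6-dimethoxy-4-(2,4,6-trimethoxyphenoxy)phenoxy]-2,3,4-trimethoxyphenoxy}-2,6-dimethoxyphenoxy)-4,6-dimethoxybenzaldehyde
Conditions: 15 (1.2 equiv), CuI (20 mol %), picolinic acid (40 mol %), K3PO4 (2 equiv), degassed DMSO, 95 °C, Ar
Reagents that add atoms: none
Why: This Ullmann diaryl ether synthesis pairs one phenol with one aryl bromide, the bromide sits between two ring hydrogens so all the hindrance lies on the phenol side where picolinate-Cu(I) copes best, and ring B is too electron-rich for a Smiles-type aryl shift in the phenoxide.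

Step 7
Reactants: 16 2-(4-{6-[2,6-dimethoxy-4-(2,4,6-trimethoxyphenoxy)phenoxy]-2,3,4-trimethoxyphenoxy}-2,6-dimethoxyphenoxy)-4,6-dimethoxybenzaldehyde
Product: 18 2-(4-{6-[2,6-dimethoxy-4-(2,4,6-trimethoxyphenoxy)phenoxy]-2,3,4-trimethoxyphenoxy}-2,6-dimethoxyphenoxy)-4,6-dimethoxyphenol, via pentamer formate 17 (not isolated)
Conditions: mCPBA (1.3 equiv), CH2Cl2, 0 °C → rt; then K2CO3 (cat.), MeOH, rt, Ar
Reagents that add atoms: mCPBA, O=C(OO)c1cccc(Cl)c1
Why: In this Baeyer–Villiger (Dakin-type) oxidation the 2,4,6-trioxygenated aryl group migrates fast at 0 °C, so the peracid is consumed before it can attack the other rings, and the phenol appears only after the oxidant is gone.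

Step 8
Reactants: 19 5-iodo-1,2,3-trimethoxybenzene; 4 4-bromo-2,6-dimethoxyphenol
Product: 20 5-bromo-1,3-dimethoxy-2-(3,4,5-trimethoxyphenoxy)benzene
Conditions: 19 (1.4 equiv), CuI (5 mol %), picolinic acid (10 mol %), K3PO4 (2 equiv), degassed DMSO, 75 °C, Ar
Reagents that add atoms: none
Why: This halogen-selective Ullmann diaryl ether synthesis works because C–I reacts with Cu(I) well before C–Br at this temperature, the bromide of 4 is further deactivated as the para-bromophenoxide, and the excess of 19 outcompetes product 20.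

Step 9
Reactants: 18 2-(4-{6-[2,6-dimethoxy-4-(2,4,6-trimethoxyphenoxy)phenoxy]-2,3,4-trimethoxyphenoxy}-2,6-dimethoxyphenoxy)-4,6-dimethoxyphenol; 20 5-bromo-1,3-dimethoxy-2-(3,4,5-trimethoxyphenoxy)benzene
Product: 21 heptadeca-O-methyl ether of the target (A–G heptamer with all 17 OH as OMe)
Conditions: 20 (1.3 equiv), CuI (25 mol %), picolinic acid (50 mol %), K3PO4 (2 equiv), degassed DMSO, 100 °C, Ar
Reagents that add atoms: none
Why: This Ullmann diaryl ether synthesis is of the same type as step 6, with a single phenol, a single unhindered aryl bromide and no other reactive group, so only rate and not selectivity is at stake.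

Step 10
Reactants: 21 heptadeca-O-methyl ether of the target
Product: 23 CNP0351377.0 (target), via perborylated heptamer 22 (not isolated)
Conditions: BBr3 (34 equiv), CH2Cl2, −78 °C → rt, 24 h, Ar; then H2O, 0 °C; Sephadex LH-20 (degassed MeOH)
Reagents that add atoms: none
Why: In this Lewis-acid O-demethylation BBr3 binds each OMe oxygen and bromide attacks the methyl carbon (SN2), the aryl–O–aryl bonds offer no sp3 carbon and stay intact, hydrolysis of the aryl borates frees all 17 phenols, and there is no stereocentre to disturb.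

## Compound list
1 | 5-bromo-1,2,3-trimethoxybenzene | COc1cc(Br)cc(OC)c1OC | starting material
2 | 1-bromo-2-[chloro(methoxy)methyl]-3,4,5-trimethoxybenzene (racemic, not isolated) | COC(Cl)c1c(Br)cc(OC)c(OC)c1OC | intermediate
3 | 6-bromo-2,3,4-trimethoxybenzaldehyde (ring C) | O=Cc1c(Br)cc(OC)c(OC)c1OC | intermediate
4 | 4-bromo-2,6-dimethoxyphenol (rings B, D and F) | COc1cc(Br)cc(OC)c1O | starting material
5 | 2-{(E)-[(6-bromo-2,3,4-trimethoxyphenyl)methylidene]amino}-2-methylpropanoic acid (not isolated) | CC(C)(/N=C/c1c(Br)cc(OC)c(OC)c1OC)C(=O)O | intermediate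
6 | 2-{(E)-[(6-(4-bromo-2,6-dimethoxyphenoxy)-2,3,4-trimethoxyphenyl)methylidene]amino}-2-methylpropanoic acid (not isolated) | CC(C)(/N=C/c1c(Oc2c(OC)cc(Br)cc2OC)cc(OC)c(OC)c1OC)C(=O)O | intermediate
7 | 6-(4-bromo-2,6-dimethoxyphenoxy)-2,3,4-trimethoxybenzaldehyde (B–C) | O=Cc1c(Oc2c(OC)cc(Br)cc2OC)cc(OC)c(OC)c1OC | intermediate
8 | 2,4,6-trimethoxyphenol (ring A) | COc1cc(OC)c(O)c(OC)c1 | starting material
9 | 6-[2,6-dimethoxy-4-(2,4,6-trimethoxyphenoxy)phenoxy]-2,3,4-trimethoxybenzaldehyde (A–B–C aldehyde) | COc1cc(OC)c(Oc2cc(OC)c(Oc3cc(OC)c(OC)c(OC)c3C=O)c(OC)c2)c(OC)c1 | intermediate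
10 | 6-[2,6-dimethoxy-4-(2,4,6-trimethoxyphenoxy)phenoxy]-2,3,4-trimethoxyphenyl formate (not isolated) | COc1cc(OC)c(Oc2cc(OC)c(Oc3cc(OC)c(OC)c(OC)c3OC=O)c(OC)c2)c(OC)c1 | intermediate
11 | 6-[2,6-dimethoxy-4-(2,4,6-trimethoxyphenoxy)phenoxy]-2,3,4-trimethoxyphenol (A–B–C phenol) | COc1cc(OC)c(Oc2cc(OC)c(Oc3cc(OC)c(OC)c(OC)c3O)c(OC)c2)c(OC)c1 | intermediate
12 | 2-bromo-4,6-dimethoxybenzaldehyde (ring E) | O=Cc1c(Br)cc(OC)cc1OC | starting material
13 | 2-{(E)-[(2-bromo-4,6-dimethoxyphenyl)methylidene]amino}-2-methylpropanoic acid (not isolated) | CC(C)(/N=C/c1c(Br)cc(OC)cc1OC)C(=O)O | intermediate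
14 | 2-{(E)-[(2-(4-bromo-2,6-dimethoxyphenoxy)-4,6-dimethoxyphenyl)methylidene]amino}-2-methylpropanoic acid (not isolated) | CC(C)(/N=C/c1c(Oc2c(OC)cc(Br)cc2OC)cc(OC)cc1OC)C(=O)O | intermediate
15 | 2-(4-bromo-2,6-dimethoxyphenoxy)-4,6-dimethoxybenzaldehyde (D–E) | O=Cc1c(Oc2c(OC)cc(Br)cc2OC)cc(OC)cc1OC | intermediate
16 | 2-(4-{6-[2,6-dimethoxy-4-(2,4,6-trimethoxyphenoxy)phenoxy]-2,3,4-trimethoxyphenoxy}-2,6-dimethoxyphenoxy)-4,6-dimethoxybenzaldehyde (A–E aldehyde) | COc1cc(OC)c(Oc2cc(OC)c(Oc3cc(OC)c(OC)c(OC)c3Oc3cc(OC)c(Oc4cc(OC)cc(OC)c4C=O)c(OC)c3)c(OC)c2)c(OC)c1 | intermediate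
17 | formate ester of 18 (A–E aryl formate, not isolated) | COc1cc(OC)c(Oc2cc(OC)c(Oc3cc(OC)c(OC)c(OC)c3Oc3cc(OC)c(Oc4cc(OC)cc(OC)c4OC=O)c(OC)c3)c(OC)c2)c(OC)c1 | intermediate
18 | 2-(4-{6-[2,6-dimethoxy-4-(2,4,6-trimethoxyphenoxy)phenoxy]-2,3,4-trimethoxyphenoxy}-2,6-dimethoxyphenoxy)-4,6-dimethoxyphenol (A–E phenol) | COc1cc(OC)c(Oc2cc(OC)c(Oc3cc(OC)c(OC)c(OC)c3Oc3cc(OC)c(Oc4cc(OC)cc(OC)c4O)c(OC)c3)c(OC)c2)c(OC)c1 | intermediate
19 | 5-iodo-1,2,3-trimethoxybenzene (ring G) | COc1cc(I)cc(OC)c1OC | starting material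
20 | 5-bromo-1,3-dimethoxy-2-(3,4,5-trimethoxyphenoxy)benzene (F–G) | COc1cc(Oc2c(OC)cc(Br)cc2OC)cc(OC)c1OC | intermediate
21 | heptadeca-O-methyl ether of the target (A–G heptamer, all 17 OH as OMe) | COc1cc(OC)c(Oc2cc(OC)c(Oc3cc(OC)c(OC)c(OC)c3Oc3cc(OC)c(Oc4cc(OC)cc(OC)c4Oc4cc(OC)c(Oc5cc(OC)c(OC)c(OC)c5)c(OC)c4)c(OC)c3)c(OC)c2)c(OC)c1 | intermediate
22 | heptadecakis(O-dibromoboryl) derivative of the target (idealised, not isolated) | BrB(Br)Oc1cc(OB(Br)Br)c(Oc2cc(OB(Br)Br)c(Oc3cc(OB(Br)Br)c(OB(Br)Br)c(OB(Br)Br)c3Oc3cc(OB(Br)Br)c(Oc4cc(OB(Br)Br)cc(OB(Br)Br)c4Oc4cc(OB(Br)Br)c(Oc5cc(OB(Br)Br)c(OB(Br)Br)c(OB(Br)Br)c5)c(OB(Br)Br)c4)c(OB(Br)Br)c3)c(OB(Br)Br)c2)c(OB(Br)Br)c1 | intermediate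
23 | CNP0351377.0 (C42H30O23, achiral) | Oc1cc(O)c(Oc2cc(O)c(Oc3cc(O)c(O)c(O)c3Oc3cc(O)c(Oc4cc(O)cc(O)c4Oc4cc(O)c(Oc5cc(O)c(O)c(O)c5)c(O)c4)c(O)c3)c(O)c2)c(O)c1 | target

## Step count and risks
Total steps: 10. Longest linear sequence: 8 (steps 1, 2, 3, 4, 6, 7, 9, 10). Steps 5 and 8 are side branches.

**Step 2 (new method).**
- Risk: imine formation on the di-ortho-substituted aldehyde may be too slow, or copper may rest as an unreactive C,N,O-chelated species. The Br/Br selectivity would then be lost.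
- The fallback uses known chemistry only. It sets out from 4 and 8 and comes back to the route at 9.
- Compound 4 is O-benzylated (BnBr, K2CO3, DMF) to 2-(benzyloxy)-5-bromo-1,3-dimethoxybenzene F1.
- F1 is joined to 8 by the ordinary CuI/picolinic acid Ullmann coupling to give 2-(benzyloxy)-1,3-dimethoxy-5-(2,4,6-trimethoxyphenoxy)benzene F2.
- Hydrogenolysis (H2, Pd/C, EtOAc) frees 2,6-dimethoxy-4-(2,4,6-trimethoxyphenoxy)phenol F3.
- F3 is coupled with 3 under the same Ullmann conditions. Only one C–Br and one O–H are then present, and the product is 9. Steps 2 and 3 are replaced by four steps.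

**Step 5 (new method, second use).**
- Risk: the same as in step 2.
- The fallback swaps metal catalysis for metal-free SNAr. It sets out from 4 and comes back at 15.
- Bought 1-fluoro-3,5-dimethoxybenzene F4 is formylated under Vilsmeier–Haack conditions (POCl3, DMF) at the less crowded position between F and OMe. This gives 2-fluoro-4,6-dimethoxybenzaldehyde F5.
- F5 and 4 are heated with K2CO3 in DMAc at 120 °C. Only the C–F bond ortho to CHO can undergo addition–elimination, so the aryl bromide is untouched and 15 results.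

**Step 10 (17-fold demethylation and isolation of an air-sensitive polyphenol).**
- Risk: precipitating borates can stall the reaction, and the crude phenol is hard to purify.
- The fallback is a trap–purify–release sequence. It sets out from 21 and comes back at 23.
- The crude product of the BBr3 treatment is not purified. It is acetylated at once (Ac2O, pyridine, Ar) to the heptadecaacetate of the target F6.
- F6 is stable on silica, so it can be separated from under-demethylated material, which is resubmitted.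
- Acid methanolysis of F6 (cat. AcCl in degassed MeOH, rt, Ar) then releases pure 23 without exposing it to base or air.

Further compounds
F1 | step 2 | 2-(benzyloxy)-5-bromo-1,3-dimethoxybenzene | COc1cc(Br)cc(OC)c1OCc1ccccc1
F2 | step 2 | 2-(benzyloxy)-1,3-dimethoxy-5-(2,4,6-trimethoxyphenoxy)benzene | COc1cc(OC)c(Oc2cc(OC)c(OCc3ccccc3)c(OC)c2)c(OC)c1
F3 | step 2 | 2,6-dimethoxy-4-(2,4,6-trimethoxyphenoxy)phenol | COc1cc(OC)c(Oc2cc(OC)c(O)c(OC)c2)c(OC)c1
F4 | step 5 | 1-fluoro-3,5-dimethoxybenzene (bought) | COc1cc(F)cc(OC)c1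
F5 | step 5 | 2-fluoro-4,6-dimethoxybenzaldehyde | O=Cc1c(F)cc(OC)cc1OC
F6 | step 10 | heptadecaacetate of the target | CC(=O)Oc1cc(OC(C)=O)c(Oc2cc(OC(C)=O)c(Oc3cc(OC(C)=O)c(OC(C)=O)c(OC(C)=O)c3Oc3cc(OC(C)=O)c(Oc4cc(OC(C)=O)cc(OC(C)=O)c4Oc4cc(OC(C)=O)c(Oc5cc(OC(C)=O)c(OC(C)=O)c(OC(C)=O)c5)c(OC(C)=O)c4)c(OC(C)=O)c3)c(OC(C)=O)c2)c(OC(C)=O)c1
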